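The synthesis rests on cutting two bonds of the γ-butyrolactone ring. C4–C1′ ties the oxygenated side chain to the β-carbon, trans to the C5 alkenyl arm. C3–CH2 is the future exocyclic methylene on the α-carbon. Both cuts lead back to a C3=C4 butenolide. In one flask, a 2-lithio-1,3-dithiane already carrying the complete silyl-protected (E)-side chain adds to C4 of (S)-5-(trityloxymethyl)furan-2(5H)-one, opposite the C5 substituent. The lactone enolate is then aminomethylated at C3 with Eschenmoser's salt. Two C–C bonds and two stereocentres result, and no ring is formed. Dithiane, CH2NMe2 and CH2OTr then serve as latent C1′ carbinol, methylene and C6=C7 arm.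

Key step: step 6

Remark on numbering and descriptors: the lactone atoms are O1, C2 (C=O), C3, C4, C5. C1′ is the side-chain carbon on C4, and C6=C7 is the alkene of the arm on C5. The C4 descriptor changes from S to R in step 8, and the C5 descriptor from S to R in step 12. Both changes come only from CIP priorities; no bond at these centres is broken. Compounds 1, 3, 7, 10 and 19 are taken as commercial.

Step 1
Reactants: 1 (S)-5-(hydroxymethyl)furan-2(5H)-one
Product: 2 (S)-5-(trityloxymethyl)furan-2(5H)-one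
Conditions: TrCl, pyridine, 4-(dimethylamino)pyridine (cat.), CH2Cl2, rt
Reagents that add atoms: trityl chloride, ClC(c1ccccc1)(c1ccccc1)c1ccccc1
Why: O-tritylation (SN1 through the trityl cation) meets only one hydroxyl group, and pyridine is too weak a base to remove the C5 proton, so the stereocentre is kept.

Step 2
Reactants: 3 3-methylbut-2-en-1-ol (prenol)
Product: 4 tert-butyl[(3-methylbut-2-enyl)oxy]diphenylsilane
Conditions: TBDPSCl, imidazole, CH2Cl2, 0 °C → rt
Reagents that add atoms: tert-butylchlorodiphenylsilane, CC(C)(C)[Si](Cl)(c1ccccc1)c1ccccc1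
Why: Imidazole-promoted O-silylation gives an ether that tolerates organolithiums and mild acid and is therefore orthogonal to the trityl ether removed in step 10.

Step 3
Reactants: 4 tert-butyl[(3-methylbut-2-enyl)oxy]diphenylsilane
Product: 5 (E)-4-(tert-butyldiphenylsilyloxy)-2-methylbut-2-en-1-ol
Conditions: SeO2 (cat.), t-BuOOH, salicylic acid (cat.), CH2Cl2, 0 °C → rt
Reagents that add atoms: tert-butyl hydroperoxide, CC(C)(C)OO (oxygen atom, passed on through SeO2)
Why: The catalytic Riley oxidation (ene reaction, then [2,3]-sigmatropic shift) hydroxylates the methyl group trans to the CH2OSi chain of a trisubstituted alkene, which fixes the E geometry of the side chain.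

Step 4
Reactants: 5 (E)-4-(tert-butyldiphenylsilyloxy)-2-methylbut-2-en-1-ol
Product: 6 (E)-(4-bromo-3-methylbut-2-enyloxy)(tert-butyl)diphenylsilane
Conditions: CBr4, PPh3, CH2Cl2, 0 °C
Reagents that add atoms: tetrabromomethane, BrC(Br)(Br)Br
Why: The Appel reaction replaces the oxyphosphonium group by bromide in a direct SN2 step at the primary allylic carbon under neutral conditions, so alkene geometry and silyl ether stay intact.

Step 5
Reactants: 6 (E)-(4-bromo-3-methylbut-2-enyloxy)(tert-butyl)diphenylsilane; 7 1,3-dithiane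
Product: 9 2-[(E)-4-(tert-butyldiphenylsilyloxy)-2-methylbut-2-enyl]-1,3-dithiane, via 2-lithio-1,3-dithiane 8 (not isolated)
Conditions: 7, n-BuLi, THF, −30 °C; then 6, −78 → −20 °C
Reagents that add atoms: none
Why: In this Corey–Seebach alkylation the soft lithiodithiane displaces the unhindered primary allylic bromide by direct SN2 attack, with the E alkene retained.

Step 6
Reactants: 9 2-[(E)-4-(tert-butyldiphenylsilyloxy)-2-methylbut-2-enyl]-1,3-dithiane; 2 (S)-5-(trityloxymethyl)furan-2(5H)-one; 10 Eschenmoser's salt (N,N-dimethylmethyleneiminium iodide)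
Product: 13 (3R,4S,5S)-3-[(dimethylamino)methyl]-4-{2-[(E)-4-(tert-butyldiphenylsilyloxy)-2-methylbut-2-enyl]-1,3-dithian-2-yl}-5-(trityloxymethyl)dihydrofuran-2(3H)-one (trans,trans lactone), via lithiated dithiane 11 (not isolated), via lithium enolate 12 (not isolated)
Conditions: 9, n-BuLi, THF, −30 °C; HMPA, −78 °C; 2 in THF, −78 °C; then solid 10, −78 → 0 °C
Reagents that add atoms: none
Why: n-BuLi removes the C2 proton of 9 and HMPA turns 11 into a solvent-separated ion pair, whose sulfur-stabilised carbanion attacks the β-carbon C4 of 2 (Michael addition) to give enolate 12, which is then alkylated at C3 by the iminium ion of 10 (Mannich reaction). The closest known reaction type is the tandem conjugate addition–enolate trapping of 2-lithio-1,3-dithianes on 5-(trityloxymethyl)butenolide, practised with halides, aldehydes and iminium salts as third component. The step forms no ring. C4 is controlled by the C5 stereocentre, because the bulky CH2OTr group covers one face of the flat ring and the nucleophile must enter from the other, so the new bond lies trans to it. C3 is controlled by the new fully substituted dithianyl carbon on C4, which sends the small electrophile to the opposite face, although this centre is erased in step 15. The step needs 1,4-attack to win over carbonyl attack and over removal of the C5 proton, which ion-pair separation, low temperature and the modest electrophilicity of a lactone carbonyl should secure.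

Step 7
Reactants: 13 trans,trans dithianyl Mannich lactone
Product: 14 (3R,4S,5S)-4-[(E)-5-(tert-butyldiphenylsilyloxy)-3-methylpent-3-enoyl]-3-[(dimethylamino)methyl]-5-(trityloxymethyl)dihydrofuran-2(3H)-one
Conditions: Hg(ClO4)2·3H2O, CaCO3, THF/H2O (5:1), 0 °C, short contact; crude product used at once
Reagents that add atoms: water, O
Why: In this thioketal hydrolysis (Corey–Seebach unmasking) thiophilic divalent mercury activates the sulfur atoms within minutes, while CaCO3 keeps the medium neutral so that trityl ether, silyl ether, amine and the base-sensitive β,γ-unsaturated ketone survive.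

Step 8
Reactants: 14 C1′ ketone
Product: 15 (3R,4R,5S)-4-[(1R,3E)-5-(tert-butyldiphenylsilyloxy)-1-hydroxy-3-methylpent-3-enyl]-3-[(dimethylamino)methyl]-5-(trityloxymethyl)dihydrofuran-2(3H)-one
Conditions: (S)-5,5-diphenyl-2-methyl-3,4-propano-1,3,2-oxazaborolidine (50 mol %), catecholborane (3 equiv), toluene, −78 → −40 °C; MeOH, then aq. NaHCO3
Reagents that add atoms: none
Why: In the Corey–Bakshi–Shibata reduction the ketone binds to the catalyst boron anti to its larger branched C4 substituent and receives hydride on one face only, so the (S)-catalyst sets 1′R by reagent control, while catecholborane at low temperature leaves lactone and alkene alone and its amine adduct falls apart on aqueous work-up.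

Step 9
Reactants: 15 (1′R)-alcohol
Product: 16 (3R,4R,5S)-4-[(1R,3E)-5-(tert-butyldiphenylsilyloxy)-1-(methacryloyloxy)-3-methylpent-3-enyl]-3-[(dimethylamino)methyl]-5-(trityloxymethyl)dihydrofuran-2(3H)-one
Conditions: methacrylic anhydride, Et3N, 4-(dimethylamino)pyridine (cat.), CH2Cl2, 0 °C → rt
Reagents that add atoms: methacrylic anhydride, C=C(C)C(=O)OC(=O)C(C)=C
Why: Nucleophile-catalysed acyl transfer esterifies the only free hydroxyl group with retention at C1′ and, run directly after step 8 without any external nucleophile, should outrun translactonisation onto C1′–O.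

Step 10
Reactants: 16 methacrylate trityl ether
Product: 17 (3R,4R,5S)-4-[(1R,3E)-5-(tert-butyldiphenylsilyloxy)-1-(methacryloyloxy)-3-methylpent-3-enyl]-3-[(dimethylamino)methyl]-5-(hydroxymethyl)dihydrofuran-2(3H)-one
Conditions: camphor-10-sulfonic acid (1.5 equiv), MeOH/CH2Cl2 (1:1), 0 °C → rt; aq. NaHCO3
Reagents that add atoms: none
Why: Acid-catalysed SN1 solvolysis of the trityl ether in methanol is much faster than cleavage of a primary TBDPS ether, and the amine simply travels as its sulfonate salt until the basic work-up.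

Step 11
Reactants: 17 primary alcohol
Product: 18 (3R,4R,5S)-4-[(1R,3E)-5-(tert-butyldiphenylsilyloxy)-1-(methacryloyloxy)-3-methylpent-3-enyl]-3-[(dimethylamino)methyl]-5-formyldihydrofuran-2(3H)-one
Conditions: Dess–Martin periodinane, CH2Cl2, 0 °C → rt
Reagents that add atoms: none
Why: The Dess–Martin oxidation stops at the aldehyde under non-aqueous, nearly neutral conditions, the released acetic acid shields the amine by protonation, and C5 is not at risk because its trans arrangement is also the thermodynamic one.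

Step 12
Reactants: 18 C5 aldehyde; 19 2-(triphenylphosphoranylidene)propanal
Product: 20 (3R,4R,5R)-4-[(1R,3E)-5-(tert-butyldiphenylsilyloxy)-1-(methacryloyloxy)-3-methylpent-3-enyl]-3-[(dimethylamino)methyl]-5-[(E)-2-methyl-3-oxoprop-1-enyl]dihydrofuran-2(3H)-one
Conditions: 19 (2 equiv), toluene, 60 °C
Reagents that add atoms: none
Why: The Wittig reaction of a stabilised formyl ylide with the activated α-acyloxy aldehyde gives the E-trisubstituted enal, and the weakly basic ylide spares the esters, the lactone and the C5 centre.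

Step 13
Reactants: 20 E-enal
Product: 21 (3R,4R,5R)-4-[(1R,3E)-5-(tert-butyldiphenylsilyloxy)-1-(methacryloyloxy)-3-methylpent-3-enyl]-3-[(dimethylamino)methyl]-5-[(E)-3-hydroxy-2-methylprop-1-enyl]dihydrofuran-2(3H)-one
Conditions: NaBH4, CeCl3·7H2O, MeOH, −78 → −40 °C
Reagents that add atoms: none
Why: The Luche reduction attacks the aldehyde carbonyl in 1,2-fashion at low temperature far faster than methacrylate or lactone, and the α-methylene unit, which borohydride would reduce, is still masked as the amine.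

Step 14
Reactants: 21 primary allylic alcohol
Product: 22 (3R,4R,5R)-5-[(E)-3-acetoxy-2-methylprop-1-enyl]-4-[(1R,3E)-5-(tert-butyldiphenylsilyloxy)-1-(methacryloyloxy)-3-methylpent-3-enyl]-3-[(dimethylamino)methyl]dihydrofuran-2(3H)-one
Conditions: Ac2O, Et3N, 4-(dimethylamino)pyridine (cat.), CH2Cl2, 0 °C
Reagents that add atoms: acetic anhydride, CC(=O)OC(C)=O
Why: Nucleophile-catalysed acetylation meets a single free, unhindered primary hydroxyl group.

Step 15
Reactants: 22 allylic acetate Mannich base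
Product: 24 (4R,5R)-5-[(E)-3-acetoxy-2-methylprop-1-enyl]-4-[(1R,3E)-5-(tert-butyldiphenylsilyloxy)-1-(methacryloyloxy)-3-methylpent-3-enyl]-3-methylenedihydrofuran-2(3H)-one, via trimethylammonium iodide 23 (not isolated)
Conditions: MeI (excess), THF, rt; evaporate; NaHCO3 (aq.), EtOAc, rt
Reagents that add atoms: iodomethane, CI (its atoms stay only in intermediate 23)
Why: Exhaustive N-methylation makes the nitrogen a leaving group and mild base then triggers a Hofmann-type E1cB elimination across C3–CH2, the standard release of an α-methylene lactone from its Mannich base, which erases C3 and leaves C4 untouched.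

Step 16
Reactants: 24 α-methylene lactone silyl ether
Product: 25 (4R,5R)-5-[(E)-3-acetoxy-2-methylprop-1-enyl]-4-[(1R,3E)-5-hydroxy-1-(methacryloyloxy)-3-methylpent-3-enyl]-3-methylenedihydrofuran-2(3H)-one (CNP0323189.1)
Conditions: HF·pyridine, pyridine/THF, 0 °C → rt
Reagents that add atoms: none
Why: Fluoride-driven Si–O cleavage with buffered HF·pyridine is non-basic, so acetate and methacrylate should neither migrate nor hydrolyse and the α-methylene lactone should not suffer Michael addition.

Compound list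
1 | (S)-5-(hydroxymethyl)furan-2(5H)-one | C1=CC(=O)O[C@@H]1CO | starting material
2 | (S)-5-(trityloxymethyl)furan-2(5H)-one | C1=CC(=O)O[C@@H]1COC(c1ccccc1)(c1ccccc1)c1ccccc1 | intermediate
3 | 3-methylbut-2-en-1-ol (prenol) | CC(C)=CCO | starting material
4 | tert-butyl[(3-methylbut-2-enyl)oxy]diphenylsilane | CC(C)=CCO[Si](C(C)(C)C)(c1ccccc1)c1ccccc1 | intermediate
5 | (E)-4-(tert-butyldiphenylsilyloxy)-2-methylbut-2-en-1-ol | OC/C(C)=C/CO[Si](C(C)(C)C)(c1ccccc1)c1ccccc1 | intermediate
6 | (E)-(4-bromo-3-methylbut-2-enyloxy)(tert-butyl)diphenylsilane | BrC/C(C)=C/CO[Si](C(C)(C)C)(c1ccccc1)c1ccccc1 | intermediate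
7 | 1,3-dithiane | C1CSCSC1 | starting material
8 | 2-lithio-1,3-dithiane | [Li]C1SCCCS1 | intermediate
9 | 2-[(E)-4-(tert-butyldiphenylsilyloxy)-2-methylbut-2-enyl]-1,3-dithiane | C1(C/C(C)=C/CO[Si](C(C)(C)C)(c2ccccc2)c2ccccc2)SCCCS1 | intermediate
10 | Eschenmoser's salt (N,N-dimethylmethyleneiminium iodide) | C=[N+](C)C.[I-] | starting material
11 | 2-lithio derivative of 9 | [Li]C1(C/C(C)=C/CO[Si](C(C)(C)C)(c2ccccc2)c2ccccc2)SCCCS1 | intermediate
12 | lithium enolate (C2–OLi, C2=C3) of the (4S,5S) Michael adduct | C1(C/C(C)=C/CO[Si](C(C)(C)C)(c2ccccc2)c2ccccc2)(SCCCS1)[C@H]1C=C(O[Li])O[C@@H]1COC(c1ccccc1)(c1ccccc1)c1ccccc1 | intermediate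
13 | (3R,4S,5S)-3-[(dimethylamino)methyl]-4-{2-[(E)-4-(tert-butyldiphenylsilyloxy)-2-methylbut-2-enyl]-1,3-dithian-2-yl}-5-(trityloxymethyl)dihydrofuran-2(3H)-one | C1(C/C(C)=C/CO[Si](C(C)(C)C)(c2ccccc2)c2ccccc2)(SCCCS1)[C@H]1[C@H](CN(C)C)C(=O)O[C@@H]1COC(c1ccccc1)(c1ccccc1)c1ccccc1 | intermediate
14 | (3R,4S,5S)-4-[(E)-5-(tert-butyldiphenylsilyloxy)-3-methylpent-3-enoyl]-3-[(dimethylamino)methyl]-5-(trityloxymethyl)dihydrofuran-2(3H)-one | O=C(C/C(C)=C/CO[Si](C(C)(C)C)(c1ccccc1)c1ccccc1)[C@H]1[C@H](CN(C)C)C(=O)O[C@@H]1COC(c1ccccc1)(c1ccccc1)c1ccccc1 | intermediate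
15 | (3R,4R,5S)-4-[(1R,3E)-5-(tert-butyldiphenylsilyloxy)-1-hydroxy-3-methylpent-3-enyl]-3-[(dimethylamino)methyl]-5-(trityloxymethyl)dihydrofuran-2(3H)-one | O[C@H](C/C(C)=C/CO[Si](C(C)(C)C)(c1ccccc1)c1ccccc1)[C@H]1[C@H](CN(C)C)C(=O)O[C@@H]1COC(c1ccccc1)(c1ccccc1)c1ccccc1 | intermediate
16 | (3R,4R,5S)-4-[(1R,3E)-5-(tert-butyldiphenylsilyloxy)-1-(methacryloyloxy)-3-methylpent-3-enyl]-3-[(dimethylamino)methyl]-5-(trityloxymethyl)dihydrofuran-2(3H)-one | C=C(C)C(=O)O[C@H](C/C(C)=C/CO[Si](C(C)(C)C)(c1ccccc1)c1ccccc1)[C@H]1[C@H](CN(C)C)C(=O)O[C@@H]1COC(c1ccccc1)(c1ccccc1)c1ccccc1 | intermediate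
17 | 5-(hydroxymethyl) analogue of 16 (1′R,3R,4R,5S) | C=C(C)C(=O)O[C@H](C/C(C)=C/CO[Si](C(C)(C)C)(c1ccccc1)c1ccccc1)[C@H]1[C@H](CN(C)C)C(=O)O[C@@H]1CO | intermediate
18 | 5-formyl analogue of 16 (1′R,3R,4R,5S) | C=C(C)C(=O)O[C@H](C/C(C)=C/CO[Si](C(C)(C)C)(c1ccccc1)c1ccccc1)[C@H]1[C@H](CN(C)C)C(=O)O[C@@H]1C=O | intermediate
19 | 2-(triphenylphosphoranylidene)propanal | CC(C=O)=P(c1ccccc1)(c1ccccc1)c1ccccc1 | starting material
20 | 5-[(E)-2-methyl-3-oxoprop-1-enyl] lactone (1′R,3R,4R,5R) | C=C(C)C(=O)O[C@H](C/C(C)=C/CO[Si](C(C)(C)C)(c1ccccc1)c1ccccc1)[C@H]1[C@H](CN(C)C)C(=O)O[C@@H]1/C=C(\C)C=O | intermediate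
21 | 5-[(E)-3-hydroxy-2-methylprop-1-enyl] lactone (1′R,3R,4R,5R) | C=C(C)C(=O)O[C@H](C/C(C)=C/CO[Si](C(C)(C)C)(c1ccccc1)c1ccccc1)[C@H]1[C@H](CN(C)C)C(=O)O[C@@H]1/C=C(\C)CO | intermediate
22 | 5-[(E)-3-acetoxy-2-methylprop-1-enyl] lactone (1′R,3R,4R,5R) | C=C(C)C(=O)O[C@H](C/C(C)=C/CO[Si](C(C)(C)C)(c1ccccc1)c1ccccc1)[C@H]1[C@H](CN(C)C)C(=O)O[C@@H]1/C=C(\C)COC(C)=O | intermediate
23 | 3-[(trimethylammonio)methyl] iodide derived from 22 | C=C(C)C(=O)O[C@H](C/C(C)=C/CO[Si](C(C)(C)C)(c1ccccc1)c1ccccc1)[C@H]1[C@H](C[N+](C)(C)C)C(=O)O[C@@H]1/C=C(\C)COC(C)=O.[I-] | intermediate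
24 | (4R,5R)-5-[(E)-3-acetoxy-2-methylprop-1-enyl]-4-[(1R,3E)-5-(tert-butyldiphenylsilyloxy)-1-(methacryloyloxy)-3-methylpent-3-enyl]-3-methylenedihydrofuran-2(3H)-one | C=C(C)C(=O)O[C@H](C/C(C)=C/CO[Si](C(C)(C)C)(c1ccccc1)c1ccccc1)[C@H]1C(=C)C(=O)O[C@@H]1/C=C(\C)COC(C)=O | intermediate
25 | (4R,5R)-5-[(E)-3-acetoxy-2-methylprop-1-enyl]-4-[(1R,3E)-5-hydroxy-1-(methacryloyloxy)-3-methylpent-3-enyl]-3-methylenedihydrofuran-2(3H)-one (CNP0323189.1) | C=C(C)C(=O)O[C@H](C/C(C)=C/CO)[C@H]1C(=C)C(=O)O[C@@H]1/C=C(\C)COC(C)=O | target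

Total step count: 16. Longest linear sequence: 15 steps (3 → 25, steps 2 to 16); step 1 is the only step on the second branch.

Steps most likely to fail

Step 6. The 2-alkyl-dithianyl anion is hindered and strongly basic. Proton abstraction at C5 of the butenolide (followed by loss of trityloxide) or attack at the lactone carbonyl may therefore compete with attack at C4. The fallback runs from bromide 6 back to ketone 14 and uses a softer, less basic acyl-anion equivalent. Bis(phenylthio)methane is deprotonated (n-BuLi, THF, 0 °C) to bis(phenylthio)methyllithium F1 and alkylated with 6 to the acyclic thioacetal F2. n-BuLi/TMEDA converts this into the doubly phenylthio-stabilised carbanion F3, a class of nucleophile that adds 1,4 to butenolides even without a polar additive. Addition to 2 gives the lithium enolate F4, which is trapped with 10 to give the bis(phenylthio) Mannich lactone F5. Hydrolysis under the conditions of step 7 then delivers 14.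

Step 7. Hydrolysis of the crowded thioketal may be slow enough for divalent mercury to engage the amine or the trisubstituted alkene. A long contact time also favours migration of the double bond into conjugation or β-elimination of the lactone carboxylate, both helped by the internal amine base. The fallback runs from 9 and 2 back to alcohol 15, and the nitrogen enters only after C1′ has been unmasked and reduced. Enolate 12, made as in step 6, is quenched with aqueous NH4Cl to give the C3-unsubstituted dithianyl lactone F6. With no amine in the molecule, metal-free alkylative hydrolysis (MeI, CaCO3, aqueous MeCN) gives the keto lactone F7. The reduction of step 8 gives the (1′R)-hydroxy lactone F8. LiN(i-Pr)2 (2.3 equiv, THF, −78 °C) then forms the alkoxide enolate dianion F9, whose carbon terminus is aminomethylated with 10 anti to the C4 substituent to give 15.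

Step 8. Facial selectivity may be eroded by a mismatch between the catalyst and the resident stereocentres. The amine may also tie up the boron reagents and open an uncatalysed background reduction. The fallback runs from 14 back to 16 and relies on stereoinversion instead of direct control. The enantiomeric (R)-5,5-diphenyl-2-methyl-3,4-propano-1,3,2-oxazaborolidine with catecholborane gives the (1′S)-alcohol F10. Mitsunobu esterification with methacrylic acid (PPh3, DIAD, toluene, 0 °C) inverts C1′ and installs the ester in the same operation, giving 16. A mixture of epimers can thus be separated and both halves carried on to 16, one by step 9 and the other by the Mitsunobu reaction.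

Further compounds
F1 | step 6 | bis(phenylthio)methyllithium | [Li]C(Sc1ccccc1)Sc1ccccc1
F2 | step 6 | tert-butyl{[(E)-3-methyl-5,5-bis(phenylthio)pent-2-enyl]oxy}diphenylsilane | C(C/C(C)=C/CO[Si](C(C)(C)C)(c1ccccc1)c1ccccc1)(Sc1ccccc1)Sc1ccccc1
F3 | step 6 | 5-lithio derivative of F2 | [Li]C(C/C(C)=C/CO[Si](C(C)(C)C)(c1ccccc1)c1ccccc1)(Sc1ccccc1)Sc1ccccc1
F4 | step 6 | lithium enolate of the (4S,5S) bis(phenylthio) Michael adduct | C(C/C(C)=C/CO[Si](C(C)(C)C)(c1ccccc1)c1ccccc1)(Sc1ccccc1)(Sc1ccccc1)[C@H]1C=C(O[Li])O[C@@H]1COC(c1ccccc1)(c1ccccc1)c1ccccc1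
F5 | step 6 | (3R,4S,5S)-4-[(E)-5-(tert-butyldiphenylsilyloxy)-3-methyl-1,1-bis(phenylthio)pent-3-enyl]-3-[(dimethylamino)methyl]-5-(trityloxymethyl)dihydrofuran-2(3H)-one | C(C/C(C)=C/CO[Si](C(C)(C)C)(c1ccccc1)c1ccccc1)(Sc1ccccc1)(Sc1ccccc1)[C@H]1[C@H](CN(C)C)C(=O)O[C@@H]1COC(c1ccccc1)(c1ccccc1)c1ccccc1
F6 | step 7 | (4S,5S)-4-{2-[(E)-4-(tert-butyldiphenylsilyloxy)-2-methylbut-2-enyl]-1,3-dithian-2-yl}-5-(trityloxymethyl)dihydrofuran-2(3H)-one | C1(C/C(C)=C/CO[Si](C(C)(C)C)(c2ccccc2)c2ccccc2)(SCCCS1)[C@H]1CC(=O)O[C@@H]1COC(c1ccccc1)(c1ccccc1)c1ccccc1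
F7 | step 7 | (4S,5S)-4-[(E)-5-(tert-butyldiphenylsilyloxy)-3-methylpent-3-enoyl]-5-(trityloxymethyl)dihydrofuran-2(3H)-one | O=C(C/C(C)=C/CO[Si](C(C)(C)C)(c1ccccc1)c1ccccc1)[C@H]1CC(=O)O[C@@H]1COC(c1ccccc1)(c1ccccc1)c1ccccc1
F8 | step 7 | (4R,5S)-4-[(1R,3E)-5-(tert-butyldiphenylsilyloxy)-1-hydroxy-3-methylpent-3-enyl]-5-(trityloxymethyl)dihydrofuran-2(3H)-one | O[C@H](C/C(C)=C/CO[Si](C(C)(C)C)(c1ccccc1)c1ccccc1)[C@H]1CC(=O)O[C@@H]1COC(c1ccccc1)(c1ccccc1)c1ccccc1
F9 | step 7 | dilithium alkoxide enolate of F8 | [Li]O[C@H](C/C(C)=C/CO[Si](C(C)(C)C)(c1ccccc1)c1ccccc1)[C@H]1C=C(O[Li])O[C@@H]1COC(c1ccccc1)(c1ccccc1)c1ccccc1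
F10 | step 8 | (3R,4R,5S)-4-[(1S,3E)-5-(tert-butyldiphenylsilyloxy)-1-hydroxy-3-methylpent-3-enyl]-3-[(dimethylamino)methyl]-5-(trityloxymethyl)dihydrofuran-2(3H)-one | O[C@@H](C/C(C)=C/CO[Si](C(C)(C)C)(c1ccccc1)c1ccccc1)[C@H]1[C@H](CN(C)C)C(=O)O[C@@H]1COC(c1ccccc1)(c1ccccc1)c1ccccc1
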